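The flavone is cut back to a 2',4',6'-trihydroxychalcone, and ring A of that chalcone to an open-chain cinnamoyl triketo ester. Ring A carries oxygen at C5, C7 and C8a and the C4 acyl carbon at C4a, the 1,3,5-trioxygenated acylbenzene pattern of a folded polyketide. One hydroxide-mediated Claisen ring closure (C4a–C8a bond) with aromatisation therefore builds the whole phloroglucinol ring from a chain that already holds the complete, protected erythro side chain. The precursor is methyl (E)-9-aryl-3,5,7-trioxonon-8-enoate 12, made by acylating a diketo ester trianion with a Heck-derived cinnamoyl Weinreb amide. Both stereocentres come from an auxiliary-controlled anti glycolate aldol.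

Key step: step 7

Remark: the target is the erythro isomer (carbinol carbon R, aryloxy carbon S; the two oxygens anti along the extended three-carbon chain), so an anti aldol is needed; compounds 1, 2, 4, 9 and 11 are taken as purchasable.

Step 1
Reactants: 1 4-bromo-2,6-dimethoxyphenol; 2 (4S)-4-benzyl-3-(chloroacetyl)-1,3-oxazolidin-2-one
Product: 3 (4S)-4-benzyl-3-[(4-bromo-2,6-dimethoxyphenoxy)acetyl]-1,3-oxazolidin-2-one
Conditions: K2CO3, NaI (cat.), acetone, 56 °C
Reagents that add atoms: none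
Why: Williamson etherification, in which the phenoxide displaces halide from the α-halo imide by SN2 (iodide exchange raises the rate) much faster than it attacks the imide carbonyl, and no stereocentre is involved.

Step 2
Reactants: 3 (4S)-4-benzyl-3-[(4-bromo-2,6-dimethoxyphenoxy)acetyl]-1,3-oxazolidin-2-one; 4 4-(benzyloxy)-3-methoxybenzaldehyde
Product: 6 (4S)-4-benzyl-3-[(2R,3R)-3-[4-(benzyloxy)-3-methoxyphenyl]-2-(4-bromo-2,6-dimethoxyphenoxy)-3-hydroxypropanoyl]-1,3-oxazolidin-2-one, via O-trimethylsilyl aldol adduct 5 (not isolated)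
Conditions: MgCl2 (0.2 equiv), Et3N, TMSCl, EtOAc, 23 °C; then 1 M aq. HCl–THF, 0 °C
Reagents that add atoms: none
Why: Magnesium-halide-catalysed direct anti-aldol reaction of an N-acyl oxazolidinone (Evans type), in which soft enolisation gives the chelated Z-enolate, the non-enolisable aldehyde adds through a boat-like transition state on the face opposite the benzyl group so that C2 and C3 are both set R (anti), and silylation of the aldolate by TMSCl releases magnesium for turnover before brief mild acid removes the silyl group.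

Step 3
Reactants: 6 (4S)-4-benzyl-3-[(2R,3R)-3-[4-(benzyloxy)-3-methoxyphenyl]-2-(4-bromo-2,6-dimethoxyphenoxy)-3-hydroxypropanoyl]-1,3-oxazolidin-2-one
Product: 7 (1R,2S)-1-[4-(benzyloxy)-3-methoxyphenyl]-2-(4-bromo-2,6-dimethoxyphenoxy)propane-1,3-diol
Conditions: LiBH4, MeOH (1 equiv), THF, 0 °C; aq. NaOH work-up
Reagents that add atoms: none
Why: Reductive cleavage of the N-acyl oxazolidinone, in which hydride adds to the more electrophilic exocyclic imide carbonyl and the acyl carbon ends as the primary alcohol, while both stereocentres, the aryl bromide and the benzyl ether are untouched (the descriptor at the aryloxy carbon changes from R to S only because the priorities change).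

Step 4
Reactants: 7 (1R,2S)-1-[4-(benzyloxy)-3-methoxyphenyl]-2-(4-bromo-2,6-dimethoxyphenoxy)propane-1,3-diol
Product: 8 (1R,2S)-1-[4-(benzyloxy)-3-methoxyphenyl]-2-(4-bromo-2,6-dimethoxyphenoxy)-1,3-bis[(tert-butyldimethylsilyl)oxy]propane
Conditions: TBSOTf, 2,6-lutidine, CH2Cl2, −78 to 0 °C
Reagents that add atoms: tert-butyldimethylsilyl trifluoromethanesulfonate, CC(C)(C)[Si](C)(C)OS(=O)(=O)C(F)(F)F
Why: Silyl ether formation with a silyl triflate and a hindered pyridine base should cap both the primary and the hindered secondary benzylic hydroxyl at low temperature without ionising the benzylic C–O bond.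

Step 5
Reactants: 8 (1R,2S)-1-[4-(benzyloxy)-3-methoxyphenyl]-2-(4-bromo-2,6-dimethoxyphenoxy)-1,3-bis[(tert-butyldimethylsilyl)oxy]propane; 9 N-methoxy-N-methylprop-2-enamide
Product: 10 (2E)-3-[4-({(1R,2S)-1-[4-(benzyloxy)-3-methoxyphenyl]-1,3-bis[(tert-butyldimethylsilyl)oxy]propan-2-yl}oxy)-3,5-dimethoxyphenyl]-N-methoxy-N-methylprop-2-enamide
Conditions: Pd(OAc)2 (5 mol%), P(o-tol)3 (10 mol%), Et3N, DMF, 100 °C
Reagents that add atoms: none
Why: Mizoroki–Heck reaction, in which oxidative addition of the aryl bromide to zerovalent palladium, syn insertion of the acrylamide and syn β-hydride elimination should give the (E)-cinnamamide with the silyl ethers, the benzyl ether and both stereocentres as spectators.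

Step 6
Reactants: 10 (2E)-3-[4-({(1R,2S)-1-[4-(benzyloxy)-3-methoxyphenyl]-1,3-bis[(tert-butyldimethylsilyl)oxy]propan-2-yl}oxy)-3,5-dimethoxyphenyl]-N-methoxy-N-methylprop-2-enamide; 11 methyl 3,5-dioxohexanoate
Product: 12 methyl (8E)-9-[4-({(1R,2S)-1-[4-(benzyloxy)-3-methoxyphenyl]-1,3-bis[(tert-butyldimethylsilyl)oxy]propan-2-yl}oxy)-3,5-dimethoxyphenyl]-3,5,7-trioxonon-8-enoate
Conditions: 11 (2.5 equiv), LDA (7.6 equiv), THF, −78 to 0 °C; then 10, −78 to −20 °C; AcOH quench at −78 °C; crude product used at once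
Reagents that add atoms: none
Why: Weinreb ketone synthesis applied to a 1,3,5-tricarbonyl polyanion (Harris-type chain extension), in which the trilithio derivative of 11 reacts at its least stabilised terminal methyl carbanion, adds 1,2 to the amide carbonyl in preference to the electron-rich β-carbon, and the N-methoxy-N-methyl group prevents over-addition.

Step 7
Reactants: 12 methyl (8E)-9-[4-({(1R,2S)-1-[4-(benzyloxy)-3-methoxyphenyl]-1,3-bis[(tert-butyldimethylsilyl)oxy]propan-2-yl}oxy)-3,5-dimethoxyphenyl]-3,5,7-trioxonon-8-enoate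
Product: 13 (2E)-3-[4-({(1R,2S)-1-[4-(benzyloxy)-3-methoxyphenyl]-1,3-bis[(tert-butyldimethylsilyl)oxy]propan-2-yl}oxy)-3,5-dimethoxyphenyl]-1-(2,4,6-trihydroxyphenyl)prop-2-en-1-one
Conditions: KOH (2 M, H2O–MeOH–THF), argon, 0 to 23 °C; then AcOH to pH 5 at 0 °C, rapid extraction
Reagents that add atoms: none
Why: Hydroxide converts the triketo ester into its polyenolate, the carbanion at C6 (between the C5 and C7 carbonyls) adds to the ester carbon C1, methoxide leaves, and the acylated cyclohexane-1,3,5-trione tautomerises irreversibly to the phloroglucinol, i.e. an intramolecular Claisen (Dieckmann-type) condensation followed by aromatisation. The closest known reaction is the hydroxide-mediated cyclisation of 7-aryl-3,5,7-trioxoheptanoate esters to 2,4,6-trihydroxybenzophenones, the laboratory counterpart of the chalcone synthase fold. Ring A closes in the 6-exo-trig mode (enolate carbon onto an ester C=O exocyclic to the new ring), forming the C4a–C8a bond, which is equivalent to C4a–C5 in the symmetric ring. No stereocentre is created, and the two existing ones carry no acidic hydrogen and should not epimerise. The step needs Claisen closure to win over aldol closure (C2 onto the C7 ketone, the resorcylate fold) and over lactonisation to a 4-hydroxy-2-pyrone: in strong aqueous base the ketone carbonyls, C7 included, are held as enolates and are poor electrophiles, whereas the methyl ester, the weakest enolate acceptor, keeps its carbonyl character and a leaving group, and pyrone formation is an acid-promoted process. The silyl ethers, the benzyl and aryl ethers and the (E)-alkene should tolerate aqueous KOH at room temperature, and the symmetric ring A makes the later closure of ring C regiochemically unambiguous.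

Step 8
Reactants: 13 (2E)-3-[4-({(1R,2S)-1-[4-(benzyloxy)-3-methoxyphenyl]-1,3-bis[(tert-butyldimethylsilyl)oxy]propan-2-yl}oxy)-3,5-dimethoxyphenyl]-1-(2,4,6-trihydroxyphenyl)prop-2-en-1-one
Product: 15 2-[4-({(1R,2S)-1-[4-(benzyloxy)-3-methoxyphenyl]-1,3-bis[(tert-butyldimethylsilyl)oxy]propan-2-yl}oxy)-3,5-dimethoxyphenyl]-5,7-dihydroxy-4H-chromen-4-one, via 5,7-dihydroxyflavanone 14 (not isolated)
Conditions: I2 (1.2 equiv), pyridine, argon, 90 °C; aq. Na2S2O3 work-up
Reagents that add atoms: none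
Why: Iodine-mediated dehydrogenation of a flavanone formed in situ (the pyridine variant of the chalcone-to-flavone oxidative cyclisation), in which hot pyridine closes ring C by 6-endo oxa-Michael addition of either equivalent ortho phenol, the flavanone is iodinated at C3 through its enol and loses hydrogen iodide to pyridine, and the buffered medium spares the acid-sensitive benzylic silyl ether (any flavanone already present in 13 converges on the same product).

Step 9
Reactants: 15 2-[4-({(1R,2S)-1-[4-(benzyloxy)-3-methoxyphenyl]-1,3-bis[(tert-butyldimethylsilyl)oxy]propan-2-yl}oxy)-3,5-dimethoxyphenyl]-5,7-dihydroxy-4H-chromen-4-one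
Product: 16 2-[4-({(1R,2S)-1-[4-(benzyloxy)-3-methoxyphenyl]-1,3-dihydroxypropan-2-yl}oxy)-3,5-dimethoxyphenyl]-5,7-dihydroxy-4H-chromen-4-one
Conditions: TBAF (4 equiv), AcOH (4 equiv), THF, 23 to 45 °C
Reagents that add atoms: none
Why: Fluoride-induced desilylation driven by the strong Si–F bond, with acetic acid buffering so that the flavone phenols and the benzylic alcohol are not exposed to strong base and neither stereocentre is touched.

Step 10
Reactants: 16 2-[4-({(1R,2S)-1-[4-(benzyloxy)-3-methoxyphenyl]-1,3-dihydroxypropan-2-yl}oxy)-3,5-dimethoxyphenyl]-5,7-dihydroxy-4H-chromen-4-one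
Product: 17 (2S,3R)-3-[4-(benzyloxy)-3-methoxyphenyl]-2-[4-(5,7-dihydroxy-4-oxo-4H-chromen-2-yl)-2,6-dimethoxyphenoxy]-3-hydroxypropyl acetate
Conditions: Novozym 435 (immobilised Candida antarctica lipase B), vinyl acetate, THF, 45 °C
Reagents that add atoms: vinyl acetate, C=COC(C)=O
Why: Lipase-catalysed irreversible transesterification with an enol ester, in which the enzyme acylates the unhindered primary aliphatic hydroxyl and leaves the secondary benzylic hydroxyl and the phenols alone, as is known for the primary alcohol of flavonolignans, while tautomerisation of the released vinyl alcohol to acetaldehyde prevents the reverse reaction.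

Step 11
Reactants: 17 (2S,3R)-3-[4-(benzyloxy)-3-methoxyphenyl]-2-[4-(5,7-dihydroxy-4-oxo-4H-chromen-2-yl)-2,6-dimethoxyphenoxy]-3-hydroxypropyl acetate
Product: 18 (2S,3R)-2-[4-(5,7-dihydroxy-4-oxo-4H-chromen-2-yl)-2,6-dimethoxyphenoxy]-3-hydroxy-3-(4-hydroxy-3-methoxyphenyl)propyl acetate (CNP0157817.1)
Conditions: H2 (1 atm), Pd/C (palladium on carbon, 10 wt%), EtOAc–THF, 23 °C
Reagents that add atoms: none
Why: Catalytic hydrogenolysis of the aryl benzyl ether on palladium under one atmosphere of hydrogen in a neutral aprotic medium, under which the flavone C2–C3 double bond, the acetate and the secondary benzylic alcohol should persist if the reaction is stopped at full conversion.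

Compound list
1 | 4-bromo-2,6-dimethoxyphenol | COc1cc(Br)cc(OC)c1O | starting material
2 | (4S)-4-benzyl-3-(chloroacetyl)-1,3-oxazolidin-2-one | O=C(CCl)N1[C@@H](Cc2ccccc2)COC1=O | starting material
3 | (4S)-4-benzyl-3-[(4-bromo-2,6-dimethoxyphenoxy)acetyl]-1,3-oxazolidin-2-one | COc1cc(Br)cc(OC)c1OCC(=O)N1[C@@H](Cc2ccccc2)COC1=O | intermediate
4 | 4-(benzyloxy)-3-methoxybenzaldehyde | COc1cc(C=O)ccc1OCc1ccccc1 | starting material
5 | (4S)-4-benzyl-3-[(2R,3R)-3-[4-(benzyloxy)-3-methoxyphenyl]-2-(4-bromo-2,6-dimethoxyphenoxy)-3-[(trimethylsilyl)oxy]propanoyl]-1,3-oxazolidin-2-one | COc1cc([C@@H](O[Si](C)(C)C)[C@H](C(=O)N2[C@@H](Cc3ccccc3)COC2=O)Oc2c(OC)cc(Br)cc2OC)ccc1OCc1ccccc1 | intermediate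
6 | (4S)-4-benzyl-3-[(2R,3R)-3-[4-(benzyloxy)-3-methoxyphenyl]-2-(4-bromo-2,6-dimethoxyphenoxy)-3-hydroxypropanoyl]-1,3-oxazolidin-2-one | COc1cc([C@@H](O)[C@H](C(=O)N2[C@@H](Cc3ccccc3)COC2=O)Oc2c(OC)cc(Br)cc2OC)ccc1OCc1ccccc1 | intermediate
7 | (1R,2S)-1-[4-(benzyloxy)-3-methoxyphenyl]-2-(4-bromo-2,6-dimethoxyphenoxy)propane-1,3-diol | COc1cc([C@@H](O)[C@H](CO)Oc2c(OC)cc(Br)cc2OC)ccc1OCc1ccccc1 | intermediate
8 | (1R,2S)-1-[4-(benzyloxy)-3-methoxyphenyl]-2-(4-bromo-2,6-dimethoxyphenoxy)-1,3-bis[(tert-butyldimethylsilyl)oxy]propane | COc1cc([C@@H](O[Si](C)(C)C(C)(C)C)[C@H](CO[Si](C)(C)C(C)(C)C)Oc2c(OC)cc(Br)cc2OC)ccc1OCc1ccccc1 | intermediate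
9 | N-methoxy-N-methylprop-2-enamide | C=CC(=O)N(C)OC | starting material
10 | (2E)-3-[4-({(1R,2S)-1-[4-(benzyloxy)-3-methoxyphenyl]-1,3-bis[(tert-butyldimethylsilyl)oxy]propan-2-yl}oxy)-3,5-dimethoxyphenyl]-N-methoxy-N-methylprop-2-enamide | COc1cc([C@@H](O[Si](C)(C)C(C)(C)C)[C@H](CO[Si](C)(C)C(C)(C)C)Oc2c(OC)cc(/C=C/C(=O)N(C)OC)cc2OC)ccc1OCc1ccccc1 | intermediate
11 | methyl 3,5-dioxohexanoate | COC(=O)CC(=O)CC(C)=O | starting material
12 | methyl (8E)-9-[4-({(1R,2S)-1-[4-(benzyloxy)-3-methoxyphenyl]-1,3-bis[(tert-butyldimethylsilyl)oxy]propan-2-yl}oxy)-3,5-dimethoxyphenyl]-3,5,7-trioxonon-8-enoate | COc1cc([C@@H](O[Si](C)(C)C(C)(C)C)[C@H](CO[Si](C)(C)C(C)(C)C)Oc2c(OC)cc(/C=C/C(=O)CC(=O)CC(=O)CC(=O)OC)cc2OC)ccc1OCc1ccccc1 | intermediate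
13 | (2E)-3-[4-({(1R,2S)-1-[4-(benzyloxy)-3-methoxyphenyl]-1,3-bis[(tert-butyldimethylsilyl)oxy]propan-2-yl}oxy)-3,5-dimethoxyphenyl]-1-(2,4,6-trihydroxyphenyl)prop-2-en-1-one | COc1cc([C@@H](O[Si](C)(C)C(C)(C)C)[C@H](CO[Si](C)(C)C(C)(C)C)Oc2c(OC)cc(/C=C/C(=O)c3c(O)cc(O)cc3O)cc2OC)ccc1OCc1ccccc1 | intermediate
14 | 2-[4-({(1R,2S)-1-[4-(benzyloxy)-3-methoxyphenyl]-1,3-bis[(tert-butyldimethylsilyl)oxy]propan-2-yl}oxy)-3,5-dimethoxyphenyl]-5,7-dihydroxy-2,3-dihydro-4H-chromen-4-one (both C2 epimers) | COc1cc([C@@H](O[Si](C)(C)C(C)(C)C)[C@H](CO[Si](C)(C)C(C)(C)C)Oc2c(OC)cc(C3CC(=O)c4c(O)cc(O)cc4O3)cc2OC)ccc1OCc1ccccc1 | intermediate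
15 | 2-[4-({(1R,2S)-1-[4-(benzyloxy)-3-methoxyphenyl]-1,3-bis[(tert-butyldimethylsilyl)oxy]propan-2-yl}oxy)-3,5-dimethoxyphenyl]-5,7-dihydroxy-4H-chromen-4-one | COc1cc([C@@H](O[Si](C)(C)C(C)(C)C)[C@H](CO[Si](C)(C)C(C)(C)C)Oc2c(OC)cc(-c3cc(=O)c4c(O)cc(O)cc4o3)cc2OC)ccc1OCc1ccccc1 | intermediate
16 | 2-[4-({(1R,2S)-1-[4-(benzyloxy)-3-methoxyphenyl]-1,3-dihydroxypropan-2-yl}oxy)-3,5-dimethoxyphenyl]-5,7-dihydroxy-4H-chromen-4-one | COc1cc([C@@H](O)[C@H](CO)Oc2c(OC)cc(-c3cc(=O)c4c(O)cc(O)cc4o3)cc2OC)ccc1OCc1ccccc1 | intermediate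
17 | (2S,3R)-3-[4-(benzyloxy)-3-methoxyphenyl]-2-[4-(5,7-dihydroxy-4-oxo-4H-chromen-2-yl)-2,6-dimethoxyphenoxy]-3-hydroxypropyl acetate | COc1cc([C@@H](O)[C@H](COC(C)=O)Oc2c(OC)cc(-c3cc(=O)c4c(O)cc(O)cc4o3)cc2OC)ccc1OCc1ccccc1 | intermediate
18 | (2S,3R)-2-[4-(5,7-dihydroxy-4-oxo-4H-chromen-2-yl)-2,6-dimethoxyphenoxy]-3-hydroxy-3-(4-hydroxy-3-methoxyphenyl)propyl acetate | COc1cc([C@@H](O)[C@H](COC(C)=O)Oc2c(OC)cc(-c3cc(=O)c4c(O)cc(O)cc4o3)cc2OC)ccc1O | target

Total step count: 11. Longest linear sequence: 11 steps (1 or 2 to 18); compounds 4, 9 and 11 enter as purchased materials.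

Steps most likely to fail

1. Step 7 (key step). The chain may instead close by aldol addition of C2 to the C7 ketone (resorcylate fold), lactonise to a 4-hydroxy-2-pyrone, or lose its ester by saponification before the ring forms. The fallback sets out from 8 and comes back at 13, so that ring A is bought instead of built.
   - Bromine–lithium exchange on 8 (n-BuLi, THF, −78 °C) and formylation with DMF should give 4-({(1R,2S)-1-[4-(benzyloxy)-3-methoxyphenyl]-1,3-bis[(tert-butyldimethylsilyl)oxy]propan-2-yl}oxy)-3,5-dimethoxybenzaldehyde F1.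
   - Commercial 2',4',6'-trihydroxyacetophenone is allylated (allyl bromide, K2CO3, acetone; the hydrogen-bonded ortho hydroxyl stays free) to 1-[2-hydroxy-4,6-bis(prop-2-en-1-yloxy)phenyl]ethan-1-one F2.
   - Claisen–Schmidt condensation of F1 with F2 (KOH, EtOH, 23 °C) should give (2E)-3-[4-({(1R,2S)-1-[4-(benzyloxy)-3-methoxyphenyl]-1,3-bis[(tert-butyldimethylsilyl)oxy]propan-2-yl}oxy)-3,5-dimethoxyphenyl]-1-[2-hydroxy-4,6-bis(prop-2-en-1-yloxy)phenyl]prop-2-en-1-one F3.
   - Palladium-catalysed deallylation (Pd(PPh3)4, morpholine, THF, 23 °C) then returns chalcone 13.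

2. Step 6. Trianion formation may be incomplete, the carbanion may add in conjugate fashion, or the free triketo ester may cyclise during quench and isolation. The fallback sets out from 10 and comes back at 12; it uses a milder dianion and releases the triketo ester under neutral conditions.
   - Commercial 2,2,6-trimethyl-4H-1,3-dioxin-4-one is enolised (LiHMDS, THF, −78 °C) and C-acetylated (acetyl chloride) to 2,2-dimethyl-6-(2-oxopropyl)-4H-1,3-dioxin-4-one F4.
   - The dianion of F4 (LDA, 2 equiv, THF, −78 °C) is acylated at its terminal methyl by Weinreb amide 10 to give 6-[(5E)-6-[4-({(1R,2S)-1-[4-(benzyloxy)-3-methoxyphenyl]-1,3-bis[(tert-butyldimethylsilyl)oxy]propan-2-yl}oxy)-3,5-dimethoxyphenyl]-2,4-dioxohex-5-en-1-yl]-2,2-dimethyl-4H-1,3-dioxin-4-one F5.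
   - Thermolysis of F5 in toluene with methanol (100 °C; retro-[4+2] loss of acetone and trapping of the acylketene) should give 12.

3. Step 2. The aryloxy oxygen may join the magnesium chelate and erode the anti/syn or the facial preference, and addition to the electron-rich aldehyde may be slow enough for turnover to stall. The fallback sets out from 1 and comes back at 7; it uses a syn aldol followed by inversion.
   - Alkylation of 1 with the commercial enantiomer of 2 (K2CO3, NaI, acetone) gives (4R)-4-benzyl-3-[(4-bromo-2,6-dimethoxyphenoxy)acetyl]-1,3-oxazolidin-2-one F6.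
   - Boron-mediated Evans syn-aldol reaction with 4 (Bu2BOTf, iPr2NEt, CH2Cl2, −78 to 0 °C) gives (4R)-4-benzyl-3-[(2R,3S)-3-[4-(benzyloxy)-3-methoxyphenyl]-2-(4-bromo-2,6-dimethoxyphenoxy)-3-hydroxypropanoyl]-1,3-oxazolidin-2-one F7.
   - Mitsunobu inversion of the benzylic carbinol (PPh3, DIAD, 4-nitrobenzoic acid, THF, 0 °C) gives (1R,2R)-1-[4-(benzyloxy)-3-methoxyphenyl]-3-[(4R)-4-benzyl-2-oxo-1,3-oxazolidin-3-yl]-2-(4-bromo-2,6-dimethoxyphenoxy)-3-oxopropyl 4-nitrobenzoate F8.
   - LiBH4 (THF, MeOH, 0 °C) cleaves both the auxiliary and the ester to give diol 7.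

Further compounds
F1 | step 7 | 4-({(1R,2S)-1-[4-(benzyloxy)-3-methoxyphenyl]-1,3-bis[(tert-butyldimethylsilyl)oxy]propan-2-yl}oxy)-3,5-dimethoxybenzaldehyde | COc1cc([C@@H](O[Si](C)(C)C(C)(C)C)[C@H](CO[Si](C)(C)C(C)(C)C)Oc2c(OC)cc(C=O)cc2OC)ccc1OCc1ccccc1
F2 | step 7 | 1-[2-hydroxy-4,6-bis(prop-2-en-1-yloxy)phenyl]ethan-1-one | CC(=O)c1c(O)cc(OCC=C)cc1OCC=C
F3 | step 7 | (2E)-3-[4-({(1R,2S)-1-[4-(benzyloxy)-3-methoxyphenyl]-1,3-bis[(tert-butyldimethylsilyl)oxy]propan-2-yl}oxy)-3,5-dimethoxyphenyl]-1-[2-hydroxy-4,6-bis(prop-2-en-1-yloxy)phenyl]prop-2-en-1-one | COc1cc([C@@H](O[Si](C)(C)C(C)(C)C)[C@H](CO[Si](C)(C)C(C)(C)C)Oc2c(OC)cc(/C=C/C(=O)c3c(O)cc(OCC=C)cc3OCC=C)cc2OC)ccc1OCc1ccccc1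
F4 | step 6 | 2,2-dimethyl-6-(2-oxopropyl)-4H-1,3-dioxin-4-one | CC(=O)CC1=CC(=O)OC(C)(C)O1
F5 | step 6 | 6-[(5E)-6-[4-({(1R,2S)-1-[4-(benzyloxy)-3-methoxyphenyl]-1,3-bis[(tert-butyldimethylsilyl)oxy]propan-2-yl}oxy)-3,5-dimethoxyphenyl]-2,4-dioxohex-5-en-1-yl]-2,2-dimethyl-4H-1,3-dioxin-4-one | COc1cc([C@@H](O[Si](C)(C)C(C)(C)C)[C@H](CO[Si](C)(C)C(C)(C)C)Oc2c(OC)cc(/C=C/C(=O)CC(=O)CC3=CC(=O)OC(C)(C)O3)cc2OC)ccc1OCc1ccccc1
F6 | step 2 | (4R)-4-benzyl-3-[(4-bromo-2,6-dimethoxyphenoxy)acetyl]-1,3-oxazolidin-2-one | COc1cc(Br)cc(OC)c1OCC(=O)N1[C@H](Cc2ccccc2)COC1=O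
F7 | step 2 | (4R)-4-benzyl-3-[(2R,3S)-3-[4-(benzyloxy)-3-methoxyphenyl]-2-(4-bromo-2,6-dimethoxyphenoxy)-3-hydroxypropanoyl]-1,3-oxazolidin-2-one | COc1cc([C@H](O)[C@H](C(=O)N2[C@H](Cc3ccccc3)COC2=O)Oc2c(OC)cc(Br)cc2OC)ccc1OCc1ccccc1
F8 | step 2 | (1R,2R)-1-[4-(benzyloxy)-3-methoxyphenyl]-3-[(4R)-4-benzyl-2-oxo-1,3-oxazolidin-3-yl]-2-(4-bromo-2,6-dimethoxyphenoxy)-3-oxopropyl 4-nitrobenzoate | COc1cc([C@@H](OC(=O)c2ccc(cc2)[N+](=O)[O-])[C@H](C(=O)N2[C@H](Cc3ccccc3)COC2=O)Oc2c(OC)cc(Br)cc2OC)ccc1OCc1ccccc1
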